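(The earlier runs and the new flask are simulated from invented constants, and the scatter is random.)

The target forms on the enzyme from starting material and second substrate. Off the enzyme, starting material and target can join to give side product, and target can go on to over-reaction product.

| setting | grey | amber | teal | maple | birch |
|---|---|---|---|---|---|
| starting material | 0.048 M | 0.067 M | 0.11 M | 0.040 M | 0.12 M |
| second substrate | 0.126 M (fed, over 8.0 h) | 0.126 M (fed, over 8.0 h) | 0.126 M (fed, over 8.0 h) | 0.126 M | 0.126 M (fed, over 8.0 h) |
| enzyme | 60 µM | 60 µM | 60 µM | 60 µM | 60 µM |
| remark | run made earlier; the fed solution adds 0.20 times the starting volume | run made earlier; the fed solution adds 0.20 times the starting volume | run made earlier; the fed solution adds 0.20 times the starting volume | everything together at the start, the whole solution of second substrate included, so that from the start the volume is larger by 0.20 times the starting volume | the fed solution adds 0.20 times the starting volume |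
| time |  |  |  | 12 d | 12 d |

- grey (time / d: target / %, starting material / %): 1.04: 60.4, 35.6; 1.67: 87.8, 7.4; 3.00: 94.3, 0.7; 6.00: 94.7, 0.1; 12.0: 93.7, 0.5
- amber (time / d: target / %, starting material / %): 2.50: 86.2, 3.5; 5.00: 87.6, 0.3; 8.00: 89.3, 0; 10.0: 88.3, 1.9; 12.0: 88.9, 0
- teal (time / d: target / %, starting material / %): 2.50: 57.6, 24.2; 5.00: 75.5, 0.4; 8.00: 73.6, 0; 10.0: 76.2, 0; 12.0: 73.0, 0

(standard deviation of a reading: 1 percentage point)

- in percentages every species weighs as the starting material in it: one side product counts as two
- charges are per starting volume, the dose included; the dosed solution carries all of it
- reactions considered so far: starting material + enzyme <-> starting complex; target -> over-reaction product; second substrate + starting complex <-> ternary complex; starting material + target -> side product; ternary complex -> enzyme + target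

- which one finishes higher in amount of target, in percent of the starting material charged ("neither" within 2 percentage points) (maple / birch / neither)
- amount of target at the end, in percent of the starting material charged, maple
- amount of target at the end, in percent of the starting material charged, birch

1. The plateaus look out of proportion. The grey plateau reads 5.77% short of the charge and the teal plateau 25.4% short, a ratio of 4.40 as read, for a charge ratio of 2.29.

2. Counting turnovers clears this up. The count (total turnover number) is charge over enzyme: 800 in grey, 1830 in teal. Early readings of starting material used per enzyme and day are similar, 495 d⁻¹ in grey and 556 d⁻¹ in teal. As an estimate, at this enzyme charge and a like pace, a larger count means a longer overlap of starting material and target, at higher amounts of both. Fractional loss is then taken to go with the square of the count, and the squared ratio of 5.25 is somewhat higher than the ratio read.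

3. Grey reads 3330: the turnover scale, the count over the square root of the fractional loss. Teal reads 3640. Fractional loss is then the squared ratio of count to scale.

4. Grey has a lower charge than the other runs and teal a higher one, so low-charge maple is reckoned on grey's scale and high-charge birch on teal's. This reckoning gives maple an estimated loss of 4.00%, so 96.0% target, and birch an estimated loss of 30.3%, so 69.7% target.

5. The forecast says maple, with 95.5% for maple, a little lower than this reckoning, and 70% for birch. It describes its loss per squared charge as “sagging at high loss because the target is depleted”.

6. The flasks give 95.0% in maple and 71.1% in birch, so maple finishes higher.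

    starting material + enzyme ⇌ starting complex (K = 130 M⁻¹, k = 25000 M⁻¹ h⁻¹)
    target → over-reaction product (k = 2.00 × 10⁻⁵ h⁻¹)
    second substrate + starting complex ⇌ ternary complex (K = 25.0 M⁻¹, k = 50000 M⁻¹ h⁻¹)
    starting material + target → side product (k = 0.120 M⁻¹ h⁻¹)
    ternary complex → enzyme + target (k = 36.0 h⁻¹)

In birch at 1.65 d, the side step uses target 310 times as fast as the over-reaction step. At the end birch holds 28.6% side product, beside the 30.3% reckoned from the scale, and 0.349% over-reaction product.

A neighbour of birch with 0.030 M of starting material, all else as in birch, has a count of 500, so grey's scale gives an estimated loss of 2.25% and 97.8% target. That flask gives 96.7% target, with 2.79% side product.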